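**Retrosynthetic overview**
1. Target 26 ⇒ 25 by a singlet-oxygen ene reaction (C11–OOH, C6=C7); 25 ⇒ 22 + angelic acid (ester C–O); 22 ⇒ 19 + acetone (aldol–dehydration, C7–C11).
2. 19 ⇒ 12: the 3β,4α-diol with 4β-CH3 and the trans ring fusion come from a 4-methyl-4-en-3-one by Li/NH3 reduction (C5), Rubottom oxidation (C4) and NaBH4 reduction (C3).
3. 12 ⇒ 4: C15 by cross-coupling at a C4 enol triflate, the carbonyl moved from C1 to C3 by Stork–Danheiser transposition, C1=C2 hydrogenated.
4. 4 ⇒ 2 + 3: the strategy rests on ring B (C5–C10), whose C6–C9 unit with the C8 oxygen is a 2-silyloxybutadiene added across the C5=C10 bond of a quinone that is ring A and already carries the C3 oxygen (OCH3), the C4 carbonyl and the C14 methyl on C10.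
5. Ring order: ring A is bought as the quinone, ring B is closed in the Diels–Alder step, and no further ring is formed.

Key step: step 2

Remark on numbering: eudesmane numbering is used for all intermediates (ring A = C1–C5 and C10, ring B = C5–C10, C14 on C10, C15 on C4, C11–C13 on C7; β is the face of C14).
Assumption: the target is addressed as the open hydroperoxy enone that is drawn; a possible cyclic peroxyhemiketal tautomer is treated as the same compound.

**Route**

Step 1
Reactants: 1 methyl vinyl ketone
Product: 2 2-(triisopropylsilyloxy)buta-1,3-diene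
Conditions: i-Pr3SiOTf, Et3N, Et2O, 0 °C to rt
Reagents that add atoms: triisopropylsilyl trifluoromethanesulfonate, CC(C)[Si](C(C)C)(C(C)C)OS(=O)(=O)C(F)(F)F
Why: Soft enolisation with O-silylation (silyl enol ether formation) can only enolise the ketone toward its methyl group, so the 2-silyloxy diene is the single constitutional product.

Step 2
Reactants: 2 2-(triisopropylsilyloxy)buta-1,3-diene, 3 2-methoxy-5-methyl-1,4-benzoquinone
Product: 4 cis-fused adduct, (4aR,8aS)-2-methoxy-4a-methyl-6-(triisopropylsilyloxy)-4a,5,8,8a-tetrahydronaphthalene-1,4-dione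
Conditions: [Cu((S,S)-t-Bu-box)](SbF6)2 (10 mol %), 4 Å molecular sieves, CH2Cl2, −78 to −40 °C
Reagents that add atoms: none
Why: This is a Lewis-acid-catalysed normal-demand [4+2] cycloaddition in which the quinone binds divalent copper as a five-membered chelate through the C4 carbonyl oxygen and the C3 methoxy oxygen, so that C10 (β to the bound carbonyl) becomes the electrophilic terminus and takes the nucleophilic CH2 terminus C9 of the silyloxy diene while C6 bonds to C5, the same orientation as in the uncatalysed reaction. The closest known reaction type is the enantioselective Diels–Alder reaction of chelating quinones and of α'-oxygenated enones under chiral bis(oxazoline)–copper and titanium–binaphthol Lewis acids. Ring B is closed as a six-membered ring by a concerted suprafacial cycloaddition that forms C5–C6 and C9–C10 on one face, which makes the ring fusion cis. C10 is controlled by the ligand: in the square-planar chelate the tert-butyl group beside the bound carbonyl should cover the Si face of C10, so the diene adds to the Re face of C10 (Si face of C5) and gives 10R, while C5 (S) follows from suprafacial addition and is erased in step 3. The step needs site selectivity (the methoxy-bearing C2=C3 bond is an electron-rich enol ether and stays out), regioselectivity (secured by chelation at the C4 carbonyl instead of single-point binding at the more basic C1 vinylogous ester carbonyl) and facial selectivity (ligand), whereas endo/exo selectivity is irrelevant because the diene has no terminal substituent.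

Step 3
Reactants: 4 cis-fused adduct
Product: 6 C4 enol triflate, (10R)-3-methoxy-1-oxo-8-(triisopropylsilyloxy)-11,12,13,15-tetranoreudesma-2,4,7-trien-4-yl trifluoromethanesulfonate, via potassium enolate 5 (not isolated)
Conditions: KN(SiMe3)2 (1.05 equiv), THF, −78 °C; then (5-chloropyridin-2-yl)NTf2, −78 to 0 °C
Reagents that add atoms: N-(5-chloropyridin-2-yl)-1,1,1-trifluoro-N-(trifluoromethylsulfonyl)methanesulfonamide, FC(F)(F)S(=O)(=O)N(c1ccc(Cl)cn1)S(=O)(=O)C(F)(F)F
Why: C5–H is the only enolisable hydrogen (C10 is quaternary, C2 and C3 are sp2), so deprotonation and O-sulfonylation of the enolate (enol triflate formation) should give the C4=C5 triflate and flatten the cis C5 centre.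

Step 4
Reactants: 6 C4 enol triflate
Product: 7 (10R)-3-methoxy-8-(triisopropylsilyloxy)-11,12,13-trinoreudesma-2,4,7-trien-1-one
Conditions: MeZnCl, Pd(PPh3)4 (5 mol %), THF, rt to 50 °C
Reagents that add atoms: methylzinc chloride, C[Zn]Cl
Why: Negishi cross-coupling (oxidative addition of zerovalent palladium into the electron-poor dienyl C–OTf bond, transmetallation from zinc, reductive elimination) installs C15, and the organozinc adds neither to the vinylogous ester carbonyl nor to the silyl enol ether.

Step 5
Reactants: 7 methyl trienone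
Product: 10 (10S)-11,12,13-trinoreudesma-1,4-diene-3,8-dione, via dienol 8 (not isolated), via silyloxy trienone 9 (not isolated)
Conditions: i-Bu2AlH, CH2Cl2, −78 °C; then 2 M aq. HCl, THF, 0 °C to rt
Reagents that add atoms: water, O
Why: Stork–Danheiser transposition, in which 1,2-reduction of the vinylogous ester carbonyl at C1 and acid hydrolysis of the 3-methoxy dienol through the C3 oxocarbenium ion move the carbonyl to C3 with loss of methanol and water, while the same acid hydrolyses the silyl enol ether to the C8 ketone.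

Step 6
Reactants: 10 dienedione
Product: 11 (10S)-8,8-ethylenedioxy-11,12,13-trinoreudesma-1,4-dien-3-one
Conditions: HOCH2CH2OH, TsOH·H2O (cat.), benzene, reflux (Dean–Stark)
Reagents that add atoms: ethylene glycol, OCCO
Why: Acid-catalysed ketalisation is selective for the saturated C8 ketone because the cross-conjugated C3 dienone carbonyl is much less electrophilic, the selectivity known from monoketals of bicyclic enediones.

Step 7
Reactants: 11 dienone ketal
Product: 12 (10R)-8,8-ethylenedioxy-11,12,13-trinoreudesm-4-en-3-one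
Conditions: H2 (1 atm), RhCl(PPh3)3 (5 mol %), benzene–EtOH, rt
Reagents that add atoms: none
Why: Homogeneous hydrogenation with RhCl(PPh3)3 saturates the disubstituted C1=C2 bond and leaves the tetrasubstituted C4=C5 bond, the established way from 1,4-dien-3-ones to 4-en-3-ones.

Step 8
Reactants: 12 enone ketal
Product: 14 (5R,10R)-8,8-ethylenedioxy-3-(trimethylsilyloxy)-11,12,13-trinoreudesm-3-ene (5α-H), via lithium enolate 13 (not isolated)
Conditions: Li (2.2 equiv), t-BuOH (1 equiv), NH3(l)–THF, −78 °C; isoprene; NH3 evaporated; then Me3SiCl, Et3N, THF, 0 °C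
Reagents that add atoms: chlorotrimethylsilane, C[Si](C)(C)Cl
Why: Dissolving-metal enone reduction with enolate trapping, in which the β-carbon C5 is protonated axially on the α face, anti to C14, to set the trans ring fusion, and the regiodefined C3–C4 enolate is silylated on oxygen.

Step 9
Reactants: 14 silyl enol ether
Product: 17 (4S,5R,10R)-8,8-ethylenedioxy-4α-hydroxy-11,12,13-trinoreudesman-3-one (4β-CH3), via silyloxy epoxide 15 (not isolated), via silyloxy ketone 16 (not isolated)
Conditions: mCPBA, NaHCO3, CH2Cl2, 0 °C; then K2CO3, MeOH, 0 °C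
Reagents that add atoms: 3-chloroperoxybenzoic acid, OOC(=O)c1cccc(Cl)c1
Why: Rubottom oxidation, in which the peracid epoxidises the tetrasubstituted enol ether on the α face because the axial C14 methyl shields the β face of C4, and epoxide opening with 1,4-silyl shift followed by methanolysis gives the 4α-hydroxy-4β-methyl ketone.

Step 10
Reactants: 17 hydroxy ketone
Product: 19 (3S,4S,5R,10R)-3β,4α-dihydroxy-11,12,13-trinoreudesman-8-one, via diol ketal 18 (not isolated)
Conditions: NaBH4, MeOH, 0 °C; acetone (quench); then 2 M aq. HCl, THF, rt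
Reagents that add atoms: water, O
Why: Borohydride reduction by axial hydride delivery on the α face of C3, the β face being blocked by the adjacent axial C15 methyl, should give the equatorial 3β-alcohol trans to the 4α-hydroxyl, and acid hydrolysis of the dioxolane then frees the C8 ketone.

Step 11
Reactants: 19 dihydroxy ketone
Product: 21 (3S,4S,5R,10R)-3β,4α,11-trihydroxyeudesman-8-one (C7 configuration not controlled), via trilithium enolate 20 (not isolated)
Conditions: LiN(i-Pr)2 (3.3 equiv), THF, −78 to −40 °C; acetone, −78 °C; AcOH, −78 °C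
Reagents that add atoms: acetone, CC(C)=O
Why: Directed aldol addition, in which the amide first deprotonates both hydroxyls and then removes a C7 hydrogen (C9 is neopentyl beside quaternary C10 and the Δ7 enolate is the favoured one of this trans-fused ketone), and the enolate adds to acetone to form the C7–C11 bond, the C7 centre being removed again in step 12.

Step 12
Reactants: 21 aldol
Product: 22 (3S,4S,5R,10R)-3β,4α-dihydroxyeudesm-7(11)-en-8-one
Conditions: TsOH·H2O (10 mol %), benzene, 50 °C
Reagents that add atoms: none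
Why: Acid-catalysed dehydration of the β-hydroxy ketone through its enol (aldol condensation) should give the conjugated tetrasubstituted C7=C11 enone as the thermodynamic isomer, while the C4 tertiary alcohol, which lacks such enol assistance, is expected to persist.

Step 13
Reactants: 22 dihydroxy enone, 23 angelic acid
Product: 25 (3S,4S,5R,10R)-3β-angeloyloxy-4α-hydroxyeudesm-7(11)-en-8-one, via mixed anhydride 24 (not isolated)
Conditions: 23 (3 equiv), 2,4,6-Cl3C6H2COCl, Et3N, toluene, rt; then 22, 80 °C
Reagents that add atoms: none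
Why: Mixed-anhydride (Yamaguchi-type) esterification without a nucleophilic amine catalyst should acylate the secondary equatorial 3β-hydroxyl and not the tertiary C4 hydroxyl, and the absence of a catalyst that could add reversibly to the unsaturated acyl group keeps the Z geometry of the angelate.

Step 14
Reactants: 25 angelate enone
Product: 26 (3S,4S,5R,10R)-3β-angeloyloxy-4α-hydroxy-11-hydroperoxyeudesm-6-en-8-one (CNP0161122.1)
Conditions: O2, tetraphenylporphyrin (cat.), CH2Cl2, visible light, −20 to 0 °C
Reagents that add atoms: dioxygen, O=O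
Why: Schenck ene reaction, in which singlet oxygen attacks the s-cis-locked C7=C11 enone and abstracts the hydrogen of the alkyl group geminal to the carbonyl (C6–H), so that the hydroperoxide lands on C11 and the new double bond C6=C7 stays conjugated with C8=O, while the electron-poor angelate alkene reacts far more slowly and the low-energy sensitiser cannot isomerise it.

**Compound list**
1 | methyl vinyl ketone | C=CC(C)=O | starting material
2 | 2-(triisopropylsilyloxy)buta-1,3-diene | C=CC(=C)O[Si](C(C)C)(C(C)C)C(C)C | intermediate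
3 | 2-methoxy-5-methyl-1,4-benzoquinone | COC1=CC(=O)C(C)=CC1=O | starting material
4 | (4aR,8aS)-2-methoxy-4a-methyl-6-(triisopropylsilyloxy)-4a,5,8,8a-tetrahydronaphthalene-1,4-dione (cis adduct, 5β-H, 10β-CH3) | COC1=CC(=O)[C@]2(C)CC(O[Si](C(C)C)(C(C)C)C(C)C)=CC[C@@H]2C1=O | intermediate
5 | potassium C4 enolate of 4 (C4=C5; not isolated) | COC1=CC(=O)[C@]2(C)CC(O[Si](C(C)C)(C(C)C)C(C)C)=CCC2=C1[O-].[K+] | intermediate
6 | (10R)-3-methoxy-1-oxo-8-(triisopropylsilyloxy)-11,12,13,15-tetranoreudesma-2,4,7-trien-4-yl trifluoromethanesulfonate | COC1=CC(=O)[C@]2(C)CC(O[Si](C(C)C)(C(C)C)C(C)C)=CCC2=C1OS(=O)(=O)C(F)(F)F | intermediate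
7 | (10R)-3-methoxy-8-(triisopropylsilyloxy)-11,12,13-trinoreudesma-2,4,7-trien-1-one | COC1=CC(=O)[C@]2(C)CC(O[Si](C(C)C)(C(C)C)C(C)C)=CCC2=C1C | intermediate
8 | (10R)-3-methoxy-8-(triisopropylsilyloxy)-11,12,13-trinoreudesma-2,4,7-trien-1-ol (C1 epimers; not isolated) | COC1=CC(O)[C@]2(C)CC(O[Si](C(C)C)(C(C)C)C(C)C)=CCC2=C1C | intermediate
9 | (10S)-8-(triisopropylsilyloxy)-11,12,13-trinoreudesma-1,4,7-trien-3-one (not isolated) | O=C1C=C[C@]2(C)CC(O[Si](C(C)C)(C(C)C)C(C)C)=CCC2=C1C | intermediate
10 | (10S)-11,12,13-trinoreudesma-1,4-diene-3,8-dione | O=C1C=C[C@]2(C)CC(=O)CCC2=C1C | intermediate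
11 | (10S)-8,8-ethylenedioxy-11,12,13-trinoreudesma-1,4-dien-3-one | O=C1C=C[C@]2(C)CC3(OCCO3)CCC2=C1C | intermediate
12 | (10R)-8,8-ethylenedioxy-11,12,13-trinoreudesm-4-en-3-one | O=C1CC[C@]2(C)CC3(OCCO3)CCC2=C1C | intermediate
13 | lithium (5R,10R)-8,8-ethylenedioxy-11,12,13-trinoreudesm-3-en-3-olate (5α-H; not isolated) | [Li+].[O-]C=1CC[C@]2(C)CC3(OCCO3)CC[C@H]2C=1C | intermediate
14 | (5R,10R)-8,8-ethylenedioxy-3-(trimethylsilyloxy)-11,12,13-trinoreudesm-3-ene | C[Si](C)(C)OC=1CC[C@]2(C)CC3(OCCO3)CC[C@H]2C=1C | intermediate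
15 | 3α,4α-epoxy-8,8-ethylenedioxy-3β-(trimethylsilyloxy)-11,12,13-trinor-5αH-eudesmane (not isolated) | C[Si](C)(C)O[C@]31CC[C@]2(C)CC4(OCCO4)CC[C@H]2[C@]1(C)O3 | intermediate
16 | (4S,5R,10R)-8,8-ethylenedioxy-4α-(trimethylsilyloxy)-11,12,13-trinoreudesman-3-one (not isolated) | O=C1CC[C@]2(C)CC3(OCCO3)CC[C@H]2[C@]1(C)O[Si](C)(C)C | intermediate
17 | (4S,5R,10R)-8,8-ethylenedioxy-4α-hydroxy-11,12,13-trinoreudesman-3-one | O=C1CC[C@]2(C)CC3(OCCO3)CC[C@H]2[C@]1(C)O | intermediate
18 | (3S,4S,5R,10R)-8,8-ethylenedioxy-11,12,13-trinoreudesmane-3β,4α-diol (not isolated) | O[C@H]1CC[C@]2(C)CC3(OCCO3)CC[C@H]2[C@]1(C)O | intermediate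
19 | (3S,4S,5R,10R)-3β,4α-dihydroxy-11,12,13-trinoreudesman-8-one | O[C@H]1CC[C@]2(C)CC(=O)CC[C@H]2[C@]1(C)O | intermediate
20 | trilithium 3,4-dialkoxide C7=C8 enolate of 19 (not isolated) | [Li+].[Li+].[Li+].[O-][C@H]1CC[C@]2(C)CC([O-])=CC[C@H]2[C@]1(C)[O-] | intermediate
21 | (3S,4S,5R,10R)-3β,4α,11-trihydroxyeudesman-8-one (C7 epimers) | O[C@H]1CC[C@]2(C)CC(=O)C(C(C)(C)O)C[C@H]2[C@]1(C)O | intermediate
22 | (3S,4S,5R,10R)-3β,4α-dihydroxyeudesm-7(11)-en-8-one | O[C@H]1CC[C@]2(C)CC(=O)C(=C(C)C)C[C@H]2[C@]1(C)O | intermediate
23 | angelic acid, (Z)-2-methylbut-2-enoic acid | C/C=C(/C)C(=O)O | starting material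
24 | (Z)-2-methylbut-2-enoic 2,4,6-trichlorobenzoic anhydride (not isolated) | C/C=C(/C)C(=O)OC(=O)c1c(Cl)cc(Cl)cc1Cl | intermediate
25 | (3S,4S,5R,10R)-3β-angeloyloxy-4α-hydroxyeudesm-7(11)-en-8-one | C/C=C(/C)C(=O)O[C@H]1CC[C@]2(C)CC(=O)C(=C(C)C)C[C@H]2[C@]1(C)O | intermediate
26 | (3S,4S,5R,10R)-3β-angeloyloxy-4α-hydroxy-11-hydroperoxyeudesm-6-en-8-one | C/C=C(/C)C(=O)O[C@H]1CC[C@]2(C)CC(=O)C(C(C)(C)OO)=C[C@H]2[C@]1(C)O | target

**Step count and risks**
Total step count: 14.
Longest linear sequence: 14 steps (1 to 26; compounds 3 and 23 enter as purchased materials).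

Steps most likely to fail:

1. Step 2. The two-point binding of the methoxyquinone to copper may be too weak, so that a single-point or uncatalysed pathway takes over. Facial discrimination at the C5=C10 bond, which lies far from the tert-butyl groups, would then be poor, and the C9–C10 orientation could erode. Stepwise Mukaiyama–Michael addition with silyl transfer may also compete. Fallback: setting out from 2 and 3, the cycloaddition is run without catalyst in toluene at 80 °C, where the same orientation is expected, to give the racemic cis adduct F1. The enantiomers are separated by preparative supercritical-fluid chromatography on an amylose tris(3,5-dimethylphenylcarbamate) phase; the (4aS,8aR) enantiomer F2 is set aside and the (4aR,8aS) enantiomer is compound 4, where the route is rejoined.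

2. Step 11. Enolisation of the dilithium dialkoxide may be slow or unselective, and proton transfer from acetone to the enolate or retro-aldol cleavage on quenching may return 19. Fallback: setting out from 19, silylation with Me3SiOTf and Et3N (CH2Cl2, 0 °C) under equilibrating conditions gives the 3β,4α-bis(trimethylsilyloxy) Δ7 trimethylsilyl enol ether F3. Mukaiyama aldol addition to acetone with TiCl4 (CH2Cl2, −78 °C) then gives the bis(trimethylsilyl) aldol F4, and its silyl ethers are cleaved with citric acid in methanol to return aldol 21.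

3. Step 14. Singlet oxygen may attack the angelate double bond, the ester may undergo sensitised Z-to-E isomerisation, or the ester-bearing hydroperoxide may decompose on prolonged irradiation. Fallback: the photooxygenation is moved in front of the esterification. Setting out from 22, O2, tetraphenylporphyrin and visible light give 3β,4α-dihydroxy-11-hydroperoxyeudesm-6-en-8-one F5. The hydroperoxide, the most acidic and most accessible hydroxyl, is silylated with t-BuMe2SiCl and imidazole (DMF, 0 °C) to the silyl peroxide diol F6. Acylation with mixed anhydride 24 (Et3N, toluene, 60 to 80 °C) gives the angelate silyl peroxide F7, and HF·pyridine (THF, 0 °C) releases the target 26.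

**Further compounds**
F1 | step 2 | racemic cis-2-methoxy-4a-methyl-6-(triisopropylsilyloxy)-4a,5,8,8a-tetrahydronaphthalene-1,4-dione | COC1=CC(=O)C2(C)CC(O[Si](C(C)C)(C(C)C)C(C)C)=CCC2C1=O
F2 | step 2 | (4aS,8aR)-2-methoxy-4a-methyl-6-(triisopropylsilyloxy)-4a,5,8,8a-tetrahydronaphthalene-1,4-dione | COC1=CC(=O)[C@@]2(C)CC(O[Si](C(C)C)(C(C)C)C(C)C)=CC[C@H]2C1=O
F3 | step 11 | (3S,4S,5R,10R)-3β,4α,8-tris(trimethylsilyloxy)-11,12,13-trinoreudesm-7-ene | C[Si](C)(C)O[C@H]1CC[C@]2(C)CC(O[Si](C)(C)C)=CC[C@H]2[C@]1(C)O[Si](C)(C)C
F4 | step 11 | (3S,4S,5R,10R)-11-hydroxy-3β,4α-bis(trimethylsilyloxy)eudesman-8-one (C7 epimers) | C[Si](C)(C)O[C@H]1CC[C@]2(C)CC(=O)C(C(C)(C)O)C[C@H]2[C@]1(C)O[Si](C)(C)C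
F5 | step 14 | (3S,4S,5R,10R)-3β,4α-dihydroxy-11-hydroperoxyeudesm-6-en-8-one | O[C@H]1CC[C@]2(C)CC(=O)C(C(C)(C)OO)=C[C@H]2[C@]1(C)O
F6 | step 14 | (3S,4S,5R,10R)-11-(tert-butyldimethylsilylperoxy)-3β,4α-dihydroxyeudesm-6-en-8-one | O[C@H]1CC[C@]2(C)CC(=O)C(C(C)(C)OO[Si](C)(C)C(C)(C)C)=C[C@H]2[C@]1(C)O
F7 | step 14 | (3S,4S,5R,10R)-3β-angeloyloxy-11-(tert-butyldimethylsilylperoxy)-4α-hydroxyeudesm-6-en-8-one | C/C=C(/C)C(=O)O[C@H]1CC[C@]2(C)CC(=O)C(C(C)(C)OO[Si](C)(C)C(C)(C)C)=C[C@H]2[C@]1(C)O
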